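**Retrosynthetic overview**

1. Numbering: ring C1–C14 with the stereocentre at C1, E-C3=C4(Me), Z-C7=C8(Me) and E-C11=C12(CO2Me); side chain C15(=C16H2)–C17H2–C18H2–C19H=C20Me2 on C1.
2. The only ring (14-membered carbocycle) is closed last, at C12–C13, by an intramolecular sp3–sp2 Suzuki–Miyaura coupling of a C13 alkyl pinacol boronate with a (Z)-α-iodo enoate made from the C11 aldehyde.
3. C14 and C13 are inserted one at a time between C1 and boron by two Matteson CH2 homologations, with retention at C1.
4. Key disconnection C1–C15: lithiation–borylation, in which the (−)-sparteine-lithiated C1 carbamate of the achiral C1–C11 chain inserts into the C15–B bond of the alkenyl boronate from sulcatone; the 1,2-metallate shift forms C1–C15 and the stereocentre, and the C1–B bond (not in the target) stays as the handle for lines 3 and 2.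
5. Enabling feature: C1 is the only stereocentre, a CH bonded to the exocyclic sp2 carbon C15 (of C15=C16H2, outside the ring) and to two ring CH2 groups (C2, C14), so C1 can enter as a primary carbamate carbon (a chiral carbenoid) and C15 as a migrating alkenyl group; the unsubstituted C14H2–C13H2 run that ends at the sp2 ring carbon C12 lets the same boron atom move two carbons and then close the ring.

Key step: step 9

Remark: ring numbering as in line 1 is used throughout (TBS = tert-butyldimethylsilyl, pin = pinacolato); (−)-sparteine is assumed to remove the pro-S hydrogen of the carbamate as is usual, which leads to R at C1, and the opposite sense would simply call for (+)-sparteine.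

**Route**

Step 1
Reactants: 1 nerol
Product: 2 neryl chloride
Conditions: PPh3, CCl4, reflux
Reagents that add atoms: carbon tetrachloride, ClC(Cl)(Cl)Cl
Why: Appel chlorination proceeds by SN2 displacement of the alkoxyphosphonium ion at the primary carbon, so the chloride should form without allylic transposition or isomerisation of the Z alkene (future C7=C8).

Step 2
Reactants: 2 neryl chloride
Product: 4 (4Z)-6-chloro-4-methylhex-4-en-1-ol, via chloro aldehyde 3 (not isolated)
Conditions: O3 (1 equiv, Sudan Red 7B end-point), CH2Cl2/MeOH, −78 °C; then NaBH4, −78 → 0 °C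
Reagents that add atoms: ozone, [O-][O+]=O
Why: Site-selective ozonolysis with reductive work-up: the electrophilic ozone should cleave the electron-rich isopropylidene alkene in preference to the alkene deactivated by the allylic chlorine, and NaBH4 then reduces aldehyde 3 (C11) without touching the allylic chloride.

Step 3
Reactants: 4 (4Z)-6-chloro-4-methylhex-4-en-1-ol
Product: 5 TBS ether of 4
Conditions: TBSOTf, 2,6-lutidine, CH2Cl2, −78 °C
Reagents that add atoms: tert-butyldimethylsilyl trifluoromethanesulfonate, CC(C)(C)[Si](C)(C)OS(=O)(=O)C(F)(F)F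
Why: Silylation with the silyl triflate and a hindered, non-nucleophilic base is fast at −78 °C, so the hydroxyl is capped before it or an amine can displace the allylic chloride.

Step 4
Reactants: 5 TBS ether of 4
Product: 6 (4Z)-4-methylnon-4-en-8-yn-1-yl TBS ether (C3–C11 enyne)
Conditions: propyne, n-BuLi (2 equiv), TMEDA, Et2O/hexane, −78 → 0 °C; then 5, THF, −78 °C → rt; H2O
Reagents that add atoms: propyne, CC#C
Why: Propargylation by SN2 alkylation of 1,3-dilithiopropyne at its sp3 carbon with the primary allylic chloride forms C5–C6 without SN2' attack or Z/E isomerisation, and aqueous work-up frees the terminal alkyne.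

Step 5
Reactants: 6 C3–C11 enyne
Product: 9 (3E,7Z)-11-(TBS-oxy)-4,8-dimethylundeca-3,7-dien-1-ol, via alkenylalane 7 (not isolated), via lithium alanate 8 (not isolated)
Conditions: AlMe3, Cp2ZrCl2 (cat.), CH2Cl2, 0 °C → rt; n-BuLi, hexane/THF, −78 → 0 °C; oxirane, −78 °C → rt; aq. Rochelle salt
Reagents that add atoms: trimethylaluminium, C[Al](C)C; oxirane, C1CO1
Why: Negishi zirconium-catalysed carboalumination adds methyl and aluminium syn across the terminal alkyne with methyl on the internal carbon, which fixes the E geometry of C3=C4, and the lithium alanate 8 opens oxirane with retention at the alkenyl carbon to add C2 and C1.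

Step 6
Reactants: 9 homoallylic alcohol (C1–C11)
Product: 10 N,N-diisopropylcarbamate of 9
Conditions: NaH, THF, 0 °C; i-Pr2NCOCl, reflux
Reagents that add atoms: N,N-diisopropylcarbamoyl chloride, CC(C)N(C(C)C)C(=O)Cl
Why: O-Acylation of the sodium alkoxide with the carbamoyl chloride installs the N,N-diisopropylcarbamate, which will direct the lithiation of C1 and later serve as the leaving group.

Step 7
Reactants: 11 sulcatone (6-methylhept-5-en-2-one)
Product: 13 6-methylhepta-1,5-dien-2-yl triflate, via lithium enolate 12 (not isolated)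
Conditions: LDA, THF, −78 °C; PhNTf2, −78 → 0 °C
Reagents that add atoms: N-phenylbis(trifluoromethanesulfonimide), O=S(=O)(N(c1ccccc1)S(=O)(=O)C(F)(F)F)C(F)(F)F
Why: Kinetic enolate formation takes a proton from the less hindered methyl group and O-triflation traps the terminal enolate as the 1,1-disubstituted enol triflate (any internal isomer is removed by chromatography).

Step 8
Reactants: 13 enol triflate
Product: 14 2-(6-methylhepta-1,5-dien-2-yl) pinacol boronate
Conditions: B2pin2, PdCl2(PPh3)2, PPh3, KOPh, toluene, 50 °C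
Reagents that add atoms: bis(pinacolato)diboron, CC1(C)OB(B2OC(C)(C)C(C)(C)O2)OC1(C)C
Why: Miyaura borylation (oxidative addition of Pd(0) into the alkenyl C–OTf bond, transmetallation with the phenoxide-activated diboron, reductive elimination) gives the 1-alkylvinyl boronate with the double bond in place.

Step 9
Reactants: 10 carbamate (C1–C11 chain); 14 alkenyl pinacol boronate (C15–C20)
Product: 17 (R)-allylic pinacol boronate (C1 bears Bpin and C15), via lithiated carbamate 15 (not isolated), via boronate complex 16 (not isolated)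
Conditions: s-BuLi, (−)-sparteine, Et2O, −78 °C, 5 h; 14, −78 °C, 1 h; then warm to rt
Reagents that add atoms: none
Why: Lithiation–borylation: s-BuLi/(−)-sparteine removes the pro-S hydrogen at C1 (carbamate-directed, the chiral diamine selects between the enantiotopic protons) to give the configurationally stable α-oxy organolithium 15, which is borylated by 14 with retention to the boronate complex 16. On warming, the sp2 carbon C15 migrates from boron to C1 anti to the departing carbamate (stereospecific 1,2-metallate rearrangement, inversion at C1), which forms the C1–C15 bond and the R stereocentre in one event from two achiral fragments and leaves boron on C1. The closest known reaction type is the reaction of sparteine-lithiated primary alkyl carbamates with vinyl pinacol boronates to give α-substituted allylic boronates. No ring is closed; the one new stereocentre is controlled by the reagent ((−)-sparteine) together with the fixed stereochemical course of borylation (retention) and migration (inversion). The step needs α-lithiation in preference to allylic deprotonation at C2, which the complex-induced proximity effect of the carbamate secures, and migration of carbon instead of oxygen, which the high migratory aptitude of the alkenyl group secures; the unactivated trisubstituted alkenes and the silyl ether are inert. In polarity terms C1 (a C–O carbon turned into a carbenoid) and C15 (a C–B carbon) are united on a boron template that stays behind as the handle for C14, C13 and the ring closure.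

Step 10
Reactants: 17 (R)-allylic pinacol boronate
Product: 19 (R)-C14 pinacol boronate (C1–CH2–Bpin), via chloromethyl boronate complex 18 (not isolated)
Conditions: ICH2Cl, n-BuLi, THF, −78 °C → rt
Reagents that add atoms: chloroiodomethane, ClCI
Why: Matteson homologation: (chloromethyl)lithium made in the flask adds to boron at −78 °C and, on warming, C1 migrates from boron to the CH2 carbon with loss of chloride and retention at C1, which inserts C14 once because the carbenoid is gone before migration starts.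

Step 11
Reactants: 19 (R)-C14 pinacol boronate
Product: 21 (R)-C13 pinacol boronate (C1–CH2CH2–Bpin), via chloromethyl boronate complex 20 (not isolated)
Conditions: ICH2Cl, n-BuLi, THF, −78 °C → rt
Reagents that add atoms: chloroiodomethane, ClCI
Why: A second Matteson homologation inserts C13 by 1,2-migration of the primary carbon C14, so the stereocentre is not involved.

Step 12
Reactants: 21 (R)-C13 pinacol boronate
Product: 22 C11 alcohol
Conditions: CSA (cat.), MeOH/CH2Cl2, 0 °C
Reagents that add atoms: none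
Why: Acid-catalysed methanolysis cleaves the primary silyl ether while the pinacol boronate and the alkenes are stable to catalytic acid at 0 °C.

Step 13
Reactants: 22 C11 alcohol
Product: 23 C11 aldehyde
Conditions: Dess–Martin periodinane, NaHCO3, CH2Cl2, 0 °C → rt
Reagents that add atoms: none
Why: Dess–Martin oxidation converts the primary alcohol into the aldehyde under buffered, anhydrous conditions that leave the alkyl boronate and the alkenes untouched.

Step 14
Reactants: 23 C11 aldehyde
Product: 24 (2Z)-α-iodo enoate (C11=C12(I)CO2Me, Bpin on C13)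
Conditions: Ph3P=CHCO2Me, NIS, CH2Cl2, −20 °C; then 23, −20 °C → rt
Reagents that add atoms: methyl (triphenyl-λ5-phosphanylidene)acetate, COC(=O)C=P(c1ccccc1)(c1ccccc1)c1ccccc1; N-iodosuccinimide, O=C1CCC(=O)N1I
Why: Wittig olefination with the α-iodo ester ylide (made in the flask by iodination of the stabilised ylide) places the ester trans to the chain as stabilised ylides do, so the alkenyl iodide should be Z with iodine on the side that C13 has to occupy.

Step 15
Reactants: 24 (2Z)-α-iodo enoate
Product: 25 CNP0199631.1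
Conditions: Pd(OAc)2, SPhos, K3PO4, toluene/H2O, 80 °C, high dilution (slow addition)
Reagents that add atoms: none
Why: Intramolecular B-alkyl Suzuki–Miyaura coupling (oxidative addition into the C12–I bond, transmetallation of the primary C13 boronate, reductive elimination) closes the 14-membered ring at C12–C13 with retention of the alkene geometry, which gives the E enoate with C10 and C13 cis as the target requires.

**Compound list**

1 | nerol, (2Z)-3,7-dimethylocta-2,6-dien-1-ol | OC/C=C(/C)CCC=C(C)C | starting material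
2 | neryl chloride, (2Z)-1-chloro-3,7-dimethylocta-2,6-diene | ClC/C=C(/C)CCC=C(C)C | intermediate
3 | (4Z)-6-chloro-4-methylhex-4-enal (not isolated) | ClC/C=C(/C)CCC=O | intermediate
4 | (4Z)-6-chloro-4-methylhex-4-en-1-ol | ClC/C=C(/C)CCCO | intermediate
5 | tert-butyl{[(4Z)-6-chloro-4-methylhex-4-en-1-yl]oxy}dimethylsilane | ClC/C=C(/C)CCCO[Si](C)(C)C(C)(C)C | intermediate
6 | tert-butyldimethyl{[(4Z)-4-methylnon-4-en-8-yn-1-yl]oxy}silane | C#CCC/C=C(/C)CCCO[Si](C)(C)C(C)(C)C | intermediate
7 | [(1E,5Z)-9-(TBS-oxy)-2,6-dimethylnona-1,5-dien-1-yl]dimethylalumane (not isolated) | C[Al](C)/C=C(\C)CC/C=C(/C)CCCO[Si](C)(C)C(C)(C)C | intermediate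
8 | lithium butyl[(1E,5Z)-9-(TBS-oxy)-2,6-dimethylnona-1,5-dien-1-yl]dimethylaluminate (not isolated) | [Li+].CCCC[Al-](C)(C)/C=C(\C)CC/C=C(/C)CCCO[Si](C)(C)C(C)(C)C | intermediate
9 | (3E,7Z)-11-[(tert-butyldimethylsilyl)oxy]-4,8-dimethylundeca-3,7-dien-1-ol | OCC/C=C(\C)CC/C=C(/C)CCCO[Si](C)(C)C(C)(C)C | intermediate
10 | (3E,7Z)-11-[(tert-butyldimethylsilyl)oxy]-4,8-dimethylundeca-3,7-dien-1-yl N,N-diisopropylcarbamate | CC(C)N(C(C)C)C(=O)OCC/C=C(\C)CC/C=C(/C)CCCO[Si](C)(C)C(C)(C)C | intermediate
11 | sulcatone, 6-methylhept-5-en-2-one | CC(=O)CCC=C(C)C | starting material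
12 | lithium 6-methylhepta-1,5-dien-2-olate (not isolated) | C=C(O[Li])CCC=C(C)C | intermediate
13 | 6-methylhepta-1,5-dien-2-yl trifluoromethanesulfonate | C=C(OS(=O)(=O)C(F)(F)F)CCC=C(C)C | intermediate
14 | 4,4,5,5-tetramethyl-2-(6-methylhepta-1,5-dien-2-yl)-1,3,2-dioxaborolane | C=C(B1OC(C)(C)C(C)(C)O1)CCC=C(C)C | intermediate
15 | (1S,3E,7Z)-11-(TBS-oxy)-1-lithio-4,8-dimethylundeca-3,7-dien-1-yl N,N-diisopropylcarbamate, (−)-sparteine complex (not isolated) | [Li][C@H](OC(=O)N(C(C)C)C(C)C)C/C=C(\C)CC/C=C(/C)CCCO[Si](C)(C)C(C)(C)C | intermediate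
16 | lithium [(1S,3E,7Z)-11-(TBS-oxy)-1-(diisopropylcarbamoyloxy)-4,8-dimethylundeca-3,7-dien-1-yl](6-methylhepta-1,5-dien-2-yl)(pinacolato)borate (not isolated) | [Li+].C=C(CCC=C(C)C)[B-]1(OC(C)(C)C(C)(C)O1)[C@H](OC(=O)N(C(C)C)C(C)C)C/C=C(\C)CC/C=C(/C)CCCO[Si](C)(C)C(C)(C)C | intermediate
17 | tert-butyldimethyl{[(4Z,8E,11R)-4,8,16-trimethyl-12-methylidene-11-(4,4,5,5-tetramethyl-1,3,2-dioxaborolan-2-yl)heptadeca-4,8,15-trien-1-yl]oxy}silane | C=C(CCC=C(C)C)[C@H](B1OC(C)(C)C(C)(C)O1)C/C=C(\C)CC/C=C(/C)CCCO[Si](C)(C)C(C)(C)C | intermediate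
18 | lithium (chloromethyl)(pinacolato)borate complex of 17, boron on C1 (not isolated) | [Li+].ClC[B-]1(OC(C)(C)C(C)(C)O1)[C@@H](C(=C)CCC=C(C)C)C/C=C(\C)CC/C=C(/C)CCCO[Si](C)(C)C(C)(C)C | intermediate
19 | tert-butyldimethyl{[(4Z,8E,11R)-4,8,16-trimethyl-12-methylidene-11-[(4,4,5,5-tetramethyl-1,3,2-dioxaborolan-2-yl)methyl]heptadeca-4,8,15-trien-1-yl]oxy}silane | C=C(CCC=C(C)C)[C@H](CB1OC(C)(C)C(C)(C)O1)C/C=C(\C)CC/C=C(/C)CCCO[Si](C)(C)C(C)(C)C | intermediate
20 | lithium (chloromethyl)(pinacolato)borate complex of 19, boron on C14 (not isolated) | [Li+].ClC[B-]1(OC(C)(C)C(C)(C)O1)C[C@@H](C(=C)CCC=C(C)C)C/C=C(\C)CC/C=C(/C)CCCO[Si](C)(C)C(C)(C)C | intermediate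
21 | tert-butyldimethyl{[(4Z,8E,11R)-4,8,16-trimethyl-12-methylidene-11-[2-(4,4,5,5-tetramethyl-1,3,2-dioxaborolan-2-yl)ethyl]heptadeca-4,8,15-trien-1-yl]oxy}silane | C=C(CCC=C(C)C)[C@H](CCB1OC(C)(C)C(C)(C)O1)C/C=C(\C)CC/C=C(/C)CCCO[Si](C)(C)C(C)(C)C | intermediate
22 | (4Z,8E,11R)-4,8,16-trimethyl-12-methylidene-11-[2-(4,4,5,5-tetramethyl-1,3,2-dioxaborolan-2-yl)ethyl]heptadeca-4,8,15-trien-1-ol | C=C(CCC=C(C)C)[C@H](CCB1OC(C)(C)C(C)(C)O1)C/C=C(\C)CC/C=C(/C)CCCO | intermediate
23 | (4Z,8E,11R)-4,8,16-trimethyl-12-methylidene-11-[2-(4,4,5,5-tetramethyl-1,3,2-dioxaborolan-2-yl)ethyl]heptadeca-4,8,15-trienal | C=C(CCC=C(C)C)[C@H](CCB1OC(C)(C)C(C)(C)O1)C/C=C(\C)CC/C=C(/C)CCC=O | intermediate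
24 | methyl (2Z,6Z,10E,13R)-2-iodo-6,10,18-trimethyl-14-methylidene-13-[2-(4,4,5,5-tetramethyl-1,3,2-dioxaborolan-2-yl)ethyl]nonadeca-2,6,10,17-tetraenoate | C=C(CCC=C(C)C)[C@H](CCB1OC(C)(C)C(C)(C)O1)C/C=C(\C)CC/C=C(/C)CC/C=C(\I)C(=O)OC | intermediate
25 | CNP0199631.1, methyl (1E,5Z,9E,12R)-5,9-dimethyl-12-(6-methylhepta-1,5-dien-2-yl)cyclotetradeca-1,5,9-triene-1-carboxylate | C=C(CCC=C(C)C)[C@H]1C/C=C(\C)CC/C=C(/C)CC/C=C(/C(=O)OC)CC1 | target

**Step count and risks**

Total step count: 15. Longest linear sequence: 13 steps (steps 1–6 and 9–15, from nerol).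

Step 15 (ring closure) is the most likely to fail. Transmetallation of an unactivated primary alkyl pinacol boronate is slow, and at high dilution protodeboronation, β-hydride elimination, Heck-type insertion into a nearby alkene or intermolecular coupling may compete. The fallback closes the ring at C11=C12 by olefination and sets out from 21. Oxidation of the C13–B bond (NaBO3·4H2O, THF/H2O) gives (3S,5E,9Z)-13-[(tert-butyldimethylsilyl)oxy]-6,10-dimethyl-3-(6-methylhepta-1,5-dien-2-yl)trideca-5,9-dien-1-ol F1. Appel iodination (I2, PPh3, imidazole) gives tert-butyl{[(4Z,8E,11S)-13-iodo-4,8-dimethyl-11-(6-methylhepta-1,5-dien-2-yl)trideca-4,8-dien-1-yl]oxy}dimethylsilane F2. Alkylation of the sodium salt of methyl diethylphosphonoacetate (NaH, THF/DMF) gives methyl (5R,7E,11Z)-15-[(tert-butyldimethylsilyl)oxy]-2-(diethoxyphosphoryl)-8,12-dimethyl-5-(6-methylhepta-1,5-dien-2-yl)pentadeca-7,11-dienoate F3. CSA in MeOH then frees methyl (5R,7E,11Z)-2-(diethoxyphosphoryl)-15-hydroxy-8,12-dimethyl-5-(6-methylhepta-1,5-dien-2-yl)pentadeca-7,11-dienoate F4, and Dess–Martin oxidation gives methyl (5R,7E,11Z)-2-(diethoxyphosphoryl)-8,12-dimethyl-5-(6-methylhepta-1,5-dien-2-yl)-15-oxopentadeca-7,11-dienoate F5. An intramolecular Horner–Wadsworth–Emmons reaction (LiCl, DBU, MeCN, high dilution) comes back to the route at 25.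

Step 9 (key step) is second. α-Lithiation of the long homoallylic carbamate may be incomplete or unselective (allylic deprotonation at C2, loss of configuration of the organolithium before it is trapped), and alkenyl migration in the hindered boronate complex may be slow. The fallback makes the same C1–C15 bond by a catalytic enantiotopic-group-selective Suzuki–Miyaura coupling and sets out from 6 and 13. Carboalumination of 6 (AlMe3, Cp2ZrCl2) and trapping with paraformaldehyde gives (2E,6Z)-10-[(tert-butyldimethylsilyl)oxy]-3,7-dimethyldeca-2,6-dien-1-ol F6. Appel bromination (CBr4, PPh3) gives tert-butyl{[(4Z,8E)-10-bromo-4,8-dimethyldeca-4,8-dien-1-yl]oxy}dimethylsilane F7. Alkylation of lithiated bis(pinacolato)borylmethane (LiTMP, THF) gives tert-butyl{[(4Z,8E)-4,8-dimethyl-11,11-bis(4,4,5,5-tetramethyl-1,3,2-dioxaborolan-2-yl)undeca-4,8-dien-1-yl]oxy}dimethylsilane F8. Triflate 13 is converted with LiBr under ruthenium catalysis into 2-bromo-6-methylhepta-1,5-diene F9. Coupling of F8 with F9 (Pd(OAc)2, chiral TADDOL-derived phosphoramidite, KOH, dioxane/H2O) selects one of the two enantiotopic boryl groups and comes back to the route at 17.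

Step 2 is third. Ozone may attack the chlorine-bearing alkene as well, or over-oxidise, so that site selectivity is lost. The fallback sets out from 2 and replaces ozonolysis by epoxidation and glycol-type cleavage. mCPBA at −20 °C epoxidises the remote, more electron-rich alkene to 3-[(3Z)-5-chloro-3-methylpent-3-en-1-yl]-2,2-dimethyloxirane F10. Periodic acid (THF/H2O) cleaves it to aldehyde 3, here isolated, and NaBH4 reduction comes back to the route at 4.

**Further compounds**

F1 | step 15 | (3S,5E,9Z)-13-[(tert-butyldimethylsilyl)oxy]-6,10-dimethyl-3-(6-methylhepta-1,5-dien-2-yl)trideca-5,9-dien-1-ol | C=C(CCC=C(C)C)[C@H](CCO)C/C=C(\C)CC/C=C(/C)CCCO[Si](C)(C)C(C)(C)C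
F2 | step 15 | tert-butyl{[(4Z,8E,11S)-13-iodo-4,8-dimethyl-11-(6-methylhepta-1,5-dien-2-yl)trideca-4,8-dien-1-yl]oxy}dimethylsilane | C=C(CCC=C(C)C)[C@H](CCI)C/C=C(\C)CC/C=C(/C)CCCO[Si](C)(C)C(C)(C)C
F3 | step 15 | methyl (5R,7E,11Z)-15-[(tert-butyldimethylsilyl)oxy]-2-(diethoxyphosphoryl)-8,12-dimethyl-5-(6-methylhepta-1,5-dien-2-yl)pentadeca-7,11-dienoate (both C2 epimers) | C=C(CCC=C(C)C)[C@H](CCC(C(=O)OC)P(=O)(OCC)OCC)C/C=C(\C)CC/C=C(/C)CCCO[Si](C)(C)C(C)(C)C
F4 | step 15 | methyl (5R,7E,11Z)-2-(diethoxyphosphoryl)-15-hydroxy-8,12-dimethyl-5-(6-methylhepta-1,5-dien-2-yl)pentadeca-7,11-dienoate (both C2 epimers) | C=C(CCC=C(C)C)[C@H](CCC(C(=O)OC)P(=O)(OCC)OCC)C/C=C(\C)CC/C=C(/C)CCCO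
F5 | step 15 | methyl (5R,7E,11Z)-2-(diethoxyphosphoryl)-8,12-dimethyl-5-(6-methylhepta-1,5-dien-2-yl)-15-oxopentadeca-7,11-dienoate (both C2 epimers) | C=C(CCC=C(C)C)[C@H](CCC(C(=O)OC)P(=O)(OCC)OCC)C/C=C(\C)CC/C=C(/C)CCC=O
F6 | step 9 | (2E,6Z)-10-[(tert-butyldimethylsilyl)oxy]-3,7-dimethyldeca-2,6-dien-1-ol | OC/C=C(\C)CC/C=C(/C)CCCO[Si](C)(C)C(C)(C)C
F7 | step 9 | tert-butyl{[(4Z,8E)-10-bromo-4,8-dimethyldeca-4,8-dien-1-yl]oxy}dimethylsilane | BrC/C=C(\C)CC/C=C(/C)CCCO[Si](C)(C)C(C)(C)C
F8 | step 9 | tert-butyl{[(4Z,8E)-4,8-dimethyl-11,11-bis(4,4,5,5-tetramethyl-1,3,2-dioxaborolan-2-yl)undeca-4,8-dien-1-yl]oxy}dimethylsilane | CC1(C)OB(OC1(C)C)C(B1OC(C)(C)C(C)(C)O1)C/C=C(\C)CC/C=C(/C)CCCO[Si](C)(C)C(C)(C)C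
F9 | step 9 | 2-bromo-6-methylhepta-1,5-diene | C=C(Br)CCC=C(C)C
F10 | step 2 | 3-[(3Z)-5-chloro-3-methylpent-3-en-1-yl]-2,2-dimethyloxirane (racemic) | ClC/C=C(/C)CCC1OC1(C)C
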